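North differs from north-east in one setting, its first 12 h at −10 °C instead of 50 °C, so you can reckon the difference between them rather than north itself.

| flask | E | Z | temperature | remark | time |
|---|---|---|---|---|---|
| ochre | 0.25 M | 3.5 mM | 5 °C | run made earlier |  |
| red | 0.25 M | 5.5 mM | 38 °C | run made earlier |  |
| amber | 0.12 M | 2.5 mM | 5 °C | run made earlier |  |
| north-east | 0.25 M | 2.5 mM | 50 °C |  | 2.5 d |
| north | 0.25 M | 2.5 mM |  | at −10 °C until 12 h, from then on at 50 °C | 2.5 d |
| south-west | 0.25 M | 2.5 mM | 20 °C |  | 2.5 d |
| west | 0.25 M | 2.5 mM | −10 °C |  | 2.5 d |

| run | time / d | D / % | E / % |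
|---|---|---|---|
| ochre | 1.67 | 0.7 | 99.7 |
| ochre | 3.00 | 0.3 | 100.2 |
| ochre | 8.00 | 0.1 | 100.2 |
| ochre | 20.0 | 1.0 | 101.1 |
| red | 0.833 | 0.5 | 99.7 |
| red | 2.08 | 7.0 | 93.4 |
| red | 3.00 | 12.7 | 86.7 |
| red | 4.00 | 19.8 | 80.7 |
| amber | 5.00 | 0.4 | 99.6 |
| amber | 10.0 | 0.8 | 100.1 |
| amber | 15.0 | 0.6 | 100.4 |
| amber | 20.0 | 0 | 100.1 |

(scatter of a reading: 0.5 percentage points)

- a reading or a percentage of D counts all its forms, free or not

- the flask that comes out highest in amount of D, in percent of the E charged, or "all alike" when all lie within 1.5 percentage points (north-east / north / south-west / west / all alike)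
- D at the end, in percent of the E charged, north-east
- D at the end, in percent of the E charged, north
- D at the end, in percent of the E charged, south-west
- D at the end, in percent of the E charged, west

Build the flask up one process at a time. Start with the main step, E going to D on a steady slope: between its last readings the red run climbs at 0.0667 /d, as a fraction of the E charged. Does the cold count? The ochre run at 5 °C reads 1.0 % of D after 20.0 d, against a scatter of 0.5 percentage points, so treat north's cold time as dead time. North then has 2.00 d of hot time, and hot time over total time is 0.800. This is the hot share: with a steady slope, north holds that fraction of north-east, whatever the slope is.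

Now add the wait. The red run holds 0.5 % of D at 0.833 d, and its slope runs back to zero at 1.03 d, an induction period. A wait in hot time comes off both clocks alike, so it is a small correction that pushes the ratio a little below the hot share. The rest, the size of the slope at 50 °C, needs dependences on temperature and Z that these runs leave open, but the ratio does not use it. South-west and west lie colder than the red run, so I expect D in them to stay below the scatter of 0.5 points within 2.5 d.

The forecast names north-east highest, with 24 % there, 19 % in north, 0.1 % in south-west and 0 % in west, holding that “North gains essentially nothing during its cold 12 h”.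

The flasks end at 26.5 % in north-east, 20.4 % in north, 0.0938 % in south-west and 0 % in west, so north-east is highest.

    L ⇌ D, rate k1*(cs1 - [D]) while solid is left; crystals form when [D] > cs1 (solubility = 0.0860 M, k = 0.00240 /min)
    D + Q → E + Q, rate k2*[Q] as long as [D] is above zero (k = 0.00300 /min, Ea = 104 kJ/mol)
    Z → J (k = 8.80 × 10⁻⁴ /min, Ea = 100 kJ/mol)
    E + J → Q + D (k = 0.0570 /M/min, Ea = 71.0 kJ/mol)
    E + Q → D + Q, rate k5*[Q]*[E] (k = 0.0630 /M/min, Ea = 83.0 kJ/mol)
    (constants at 50 °C)

North over north-east comes to 0.769, lower than the hot share. Solving for a wait common to both flasks gives 0.338 d of hot time and a slope of 0.123 /d, as a fraction of the E charged. In the scheme the wait goes with Z turning into J. North-east's 26.5 % is held down in part by the time allowed, since it holds 80.6 % at 25.0 d, and in part by D going back to E, without which it holds 32.6 %. North read at 25 h should then hold 2.51 % of D, and it holds 2.76 %.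

The numbers in the tables are simulated with made-up constants; noise was put on by code.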